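- Turn the question round: what would the readings have to say for this flask to stop within 40 h?

- red: G 0.60 M; run made earlier
- flask: G 0.40 M; time 40 h

red run (percent of the G charged)

| time / h | G / % | E / % | L / % |
|---|---|---|---|
| 1.33 | 77.4 | 23.2 | 0 |
| 2.50 | 71.8 | 28.3 | 0 |
| 4.00 | 70.0 | 28.7 | 1.0 |
| 5.00 | 69.6 | 28.6 | 0.9 |
| 6.00 | 70.4 | 28.7 | 2.0 |
| 8.00 | 69.6 | 27.0 | 3.2 |

(scatter of a reading: 0.5 percentage points)

- the state of affairs at 40 h: stopped, and by what, or still going (all of G has reacted / forward and back rates have come level / it is still moving)
- how much of the G has reacted by 40 h
- how much E there is at 40 h, in percent of the G charged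
- how much L there is at 40 h, in percent of the G charged

- percentages count the G that a species holds: one E or L counts as two
- the reaction counts as stopped when no species that holds the G changes by six tenths of a point or more over the second half of the time

- In the red run G and E flatten by 4.00 h while L climbs, so I read a fast equilibrium of two G with one E. One E holds two G, so cE is half its share times the charge, and K = cE/(cG·cG) reads 0.488 /M.
- I assume L grows at first order in cE. The leak constant, the L share gained per hour per unit of E share, is 0.0139 /h, read from L at 8.00 h. The scatter makes that reading uncertain by about 15.6 %.
- Its half-life of 49.7 h is longer than the 4.00 h by which the red run flattened, so I take this leak as the rate-limiting step and expect G and E to stay near balance as they drain.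
- To count as stopped, this flask's L must gain less than 0.6 percentage points over the second half, so E would have to stand below 2.15 %. At 0.40 M, before the leak has drawn on the pool, K puts E near 23.1 %, ten times that, and the leak's half-life is longer than the 40 h of this flask, so I say it is still moving.
- With E held there, L reaches 12.9 %; E sinks as L grows, so I expect slightly less.
- The forecast says it is still moving: conversion 30.5 % (25 % to 38 %), E 18.5 % (15 % to 22 %), L 12 % (7 % to 18 %). On the first order it says: “This order is assumed, since the data barely fix it.” Its L is lower than mine.
- The flask at 40 h: it is still moving, with conversion 30.9 %, E 18.3 %, L 12.2 %.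

    2 G ⇌ E (K = 0.487 /M, k = 8.82 × 10⁻⁵ /M/s)
    E → L (k = 4.22 × 10⁻⁶ /s)
    G → Z (k = 4.21 × 10⁻⁸ /s)

- Over the second half this flask's largest change is 5.9 points, and the leak constant on its E, averaged from 20.5 % at 20.0 h and 18.3 % at 40.0 h, gives 5.4 points. For the neighbour flask with 0.24 M of G, K puts E near 16.4 %, the leak constant with E held there gives L 9.12 %, and that neighbour flask holds L at 8.79 % at 40.0 h.

The data come from a simulation on assumed constants.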